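The eleven-membered carbocycle (C1 = CMe2, C2–C4 = CH2, C5/C6 = epoxide carbons, C7/C8 = CH2, C9 carrying carboxyl C12, C10 = CH, C11 = CHOBz) is opened at C3–C4. The cut rests on two features. C4 lies allylic to the E-C5=C6 alkene that later becomes the epoxide. C3 is an unfunctionalised ring CH2 on which two phenylsulfonyl groups can be parked and later stripped off. One palladium-catalysed allylic alkylation forms C3–C4, closes the ring and restores the E-alkene. The precursor is an open chain: a C4 allylic methyl carbonate at one end, a C3 bis(phenylsulfonyl)methine at the other, and C11 (R) and C12 as TBS ethers.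

Key step: step 7

Remark on numbering: the labels C1–C12 defined above are also used for the open-chain compounds.
Remark on structures: in the open-chain precursor, the macrocycle and the target, C11 is R. C8 and C11 are cis on C9=C10 (E by CIP, because C12 outranks C8). C4 and C7 are trans on C5=C6, which fits a 5R,6R trans-epoxide. These structures need no correction.
Remark on design: the C–H of a geminal bis-sulfone (pKa about 12) protonates alkenyl-lithium, -magnesium, -zinc and -copper reagents, so the C10–C11 bond is made with a weakly basic alkenylchromium(III) species. The benzoate is put on at the enal stage, before a free acid exists.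
Assumption: the TBS ether of propargyl alcohol is bought as such.

Step 1
Reactants: 1 isobutyraldehyde; 2 1,1-bis(phenylsulfonyl)ethylene
Product: 4 2,2-dimethyl-4,4-bis(phenylsulfonyl)butanal, via pyrrolidine enamine 3 (not isolated)
Conditions: 1 (5 equiv), pyrrolidine (20 mol %), PhCO2H (20 mol %), CHCl3, 0 °C → rt
Reagents that add atoms: none
Why: Enamine-catalysed Michael addition (Stork type): the nucleophilic carbon of 3 attacks the unhindered CH2 terminus of the doubly activated alkene 2 and builds quaternary C1 and the C1–C2 bond, and the product aldehyde has no α-hydrogen and so cannot react again or self-condense.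

Step 2
Reactants: 5 5-bromo-2-methylpent-2-ene; 6 tert-butyldimethyl(prop-2-yn-1-yloxy)silane
Product: 10 (E)-tert-butyl{[2-(iodomethylidene)-6-methylhept-5-en-1-yl]oxy}dimethylsilane (iodine cis to the C8 chain), via Grignard reagent 7 (not isolated), via alkylcopper 8 (not isolated), via alkenylcopper 9 (not isolated)
Conditions: Mg, Et2O, reflux; CuBr·SMe2 (1 equiv), Et2O–Me2S, −45 °C; 6, −25 °C; I2, THF, −78 → 0 °C
Reagents that add atoms: iodine, II
Why: Syn-carbocupration of a terminal alkyne puts the alkyl group on the internal carbon (C9) and copper on the terminus (C10) on the same side, the bulky and weakly Lewis-basic silyl ether oxygen offers no chelation that could reverse this regiochemistry, and iodinolysis of the C–Cu bond goes with retention, so that C8 and iodine end up cis.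

Step 3
Reactants: 4 2,2-dimethyl-4,4-bis(phenylsulfonyl)butanal; 10 (E)-alkenyl iodide
Product: 12 (4R,5E)-6-{[(tert-butyldimethylsilyl)oxy]methyl}-3,3,10-trimethyl-1,1-bis(phenylsulfonyl)undeca-5,9-dien-4-ol (C11 alcohol, 11R), via alkenylchromium(III) species 11 (not isolated)
Conditions: CrCl2 (4 equiv), valinol-derived 2-(oxazolin-2-yl)-6-methyl-N-mesylanilide ligand (4.4 equiv, recovered; the antipode that directs attack to the Re face, sense checked on 12 by Mosher esters), Et3N (4.4 equiv), NiCl2 (2 mol %), THF, rt; 10 (1.8 equiv)
Reagents that add atoms: none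
Why: Asymmetric Nozaki–Hiyama–Kishi coupling: nickel inserts into the C–I bond with retention and hands the alkenyl group to chromium(III), whose weakly basic and slowly protonated C–Cr bond should tolerate the acidic C3–H (the excess of 10 covers any loss), while the chiral ligand on chromium shields the Si face of the non-enolisable aldehyde so that Re-face attack sets C11 as R.

Step 4
Reactants: 12 C11 alcohol
Product: 13 (4R,5E)-4-[(tert-butyldimethylsilyl)oxy]-6-{[(tert-butyldimethylsilyl)oxy]methyl}-3,3,10-trimethyl-1,1-bis(phenylsulfonyl)undeca-5,9-diene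
Conditions: TBSOTf, 2,6-lutidine, CH2Cl2, 0 °C → rt
Reagents that add atoms: tert-butyldimethylsilyl triflate, CC(C)(C)[Si](C)(C)OS(=O)(=O)C(F)(F)F
Why: Silylation with a silyl triflate and a hindered pyridine base is powerful enough for the neopentylic secondary alcohol, too weakly basic to touch C3–H, and leaves the C11–O bond and hence the configuration untouched.

Step 5
Reactants: 13 bis-TBS ether
Product: 15 (2E,6E,8R)-8-[(tert-butyldimethylsilyl)oxy]-6-{[(tert-butyldimethylsilyl)oxy]methyl}-2,9,9-trimethyl-11,11-bis(phenylsulfonyl)undeca-2,6-dien-1-ol (C4 alcohol), via C4 enal 14 (not isolated)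
Conditions: SeO2 (0.3 equiv), t-BuOOH (3 equiv), salicylic acid (10 mol %), CH2Cl2, 0 °C → rt; then NaBH4, MeOH, 0 °C
Reagents that add atoms: tert-butyl hydroperoxide, CC(C)(C)OO (oxygen relayed through catalytic selenium dioxide, O=[Se]=O)
Why: Riley-type allylic oxidation (ene reaction, then [2,3]-shift) seeks the most electron-rich alkene, the terminal Me2C=CH unit, and oxidises the methyl trans to the chain to give the E product, C9=C10 being deactivated by two allylic C–O bonds and shielded by C11, and borohydride brings all enal-level material to the alcohol.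

Step 6
Reactants: 15 C4 alcohol
Product: 16 (2E,6E,8R)-8-[(tert-butyldimethylsilyl)oxy]-6-{[(tert-butyldimethylsilyl)oxy]methyl}-2,9,9-trimethyl-11,11-bis(phenylsulfonyl)undeca-2,6-dien-1-yl methyl carbonate (cyclisation precursor)
Conditions: ClCO2Me, pyridine, CH2Cl2, 0 °C
Reagents that add atoms: methyl chloroformate, COC(=O)Cl
Why: Acylation of the unhindered primary allylic alcohol with a chloroformate, in which pyridine is too weak a base to generate the C3 carbanion, so that neither C-acylation nor premature alkylation should occur.

Step 7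
Reactants: 16 cyclisation precursor
Product: 18 (5E,9E,11R)-11-[(tert-butyldimethylsilyl)oxy]-9-{[(tert-butyldimethylsilyl)oxy]methyl}-1,1,5-trimethyl-3,3-bis(phenylsulfonyl)cycloundeca-5,9-diene (route numbering), via π-allylpalladium zwitterion 17 (not isolated)
Conditions: Pd(PPh3)4 (10 mol %), dppe (12 mol %), THF, reflux; 16 added by syringe pump over 12 h (final about 1 mM)
Reagents that add atoms: none
Why: Pd(0) ionises the only ionisable group, the primary C4 carbonate, with loss of CO2, and the methoxide set free removes the acidic C3–H, so that base appears only in molecules that already carry the electrophile (zwitterion 17). The soft carbanion then attacks the allyl unit on the face away from palladium, as in any Tsuji–Trost alkylation with a stabilised nucleophile, and the closest known reaction type is the macrocyclising allylic alkylation of sulfone-stabilised carbanions, established for medium and large carbocycles. Mode of closure: end-to-end attack at the CH2 terminus C4 puts all three allyl carbons into the 11-membered ring with an endocyclic E-C5=C6, whereas attack at C6 would be an exo closure to a 9-membered ring with an isopropenyl branch. No stereocentre is formed, since C3 carries two identical sulfonyl groups and C11 is a spectator. The step needs C4 over C6, retention of the E geometry and ring over oligomer; the first two should follow from the bulk of the tertiary bis-sulfonyl carbanion, which seeks the unsubstituted terminus, and from the syn placement of the C7 chain on the allyl unit, the third from slow addition at high dilution, helped by the C1 gem-dimethyl group and by the cis arrangement of C8 and C11 on C9=C10, which fold the chain. The C11 and C12 silyl ethers are allylic but are no leaving groups for Pd(0).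

Step 8
Reactants: 18 macrocyclic bis-sulfone
Product: 20 (5E,9E,11R)-11-[(tert-butyldimethylsilyl)oxy]-9-{[(tert-butyldimethylsilyl)oxy]methyl}-1,1,5-trimethylcycloundeca-5,9-diene (route numbering), via C3 monosulfone 19 (not isolated)
Conditions: 6 % Na(Hg), Na2HPO4, MeOH–THF, −20 °C → rt
Reagents that add atoms: none
Why: Reductive desulfonylation by electron transfer cleaves the two C–S bonds in turn to sulfinate and a C3 carbanion that the medium protonates, C3 has no β-leaving group so that no Julia-type elimination can follow, and isolated alkenes and silyl ethers are not reduced under these buffered conditions.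

Step 9
Reactants: 20 bis-TBS diene
Product: 21 (5E,9E,11R)-9-(hydroxymethyl)-1,1,5-trimethylcycloundeca-5,9-dien-11-ol (route numbering)
Conditions: TBAF (4 equiv), THF, rt → 45 °C
Reagents that add atoms: none
Why: Fluoride-driven desilylation frees both alcohols at a stage where the molecule holds nothing base-sensitive, gentle warming dealing with the hindered C11 ether.

Step 10
Reactants: 21 diol
Product: 22 (5E,9E,11R)-11-hydroxy-1,1,5-trimethylcycloundeca-5,9-diene-9-carbaldehyde (route numbering)
Conditions: TEMPO (15 mol %), PhI(OAc)2 (1.1 equiv), CH2Cl2, rt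
Reagents that add atoms: none
Why: TEMPO-catalysed oxidation is very sensitive to steric hindrance and should take the primary C12 allylic alcohol, leave the neopentylic secondary C11 alcohol and stop at the enal in the absence of water, and the formyl group trans to C11 is the favoured alkene geometry, so that no isomerisation is expected.

Step 11
Reactants: 22 hydroxy enal
Product: 23 (5E,9E,11R)-9-formyl-1,1,5-trimethylcycloundeca-5,9-dien-11-yl benzoate (route numbering)
Conditions: BzCl (3 equiv), DMAP (0.5 equiv), pyridine–CH2Cl2, rt → 40 °C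
Reagents that add atoms: benzoyl chloride, O=C(Cl)c1ccccc1
Why: DMAP-catalysed acylation esterifies the hindered C11 alcohol without breaking its C–O bond (retention), and acylating before the carboxylic acid exists avoids mixed anhydrides and oligomeric esters.

Step 12
Reactants: 23 benzoate enal
Product: 24 (5E,9E,11R)-11-(benzoyloxy)-1,1,5-trimethylcycloundeca-5,9-diene-9-carboxylic acid (route numbering)
Conditions: NaClO2, NaH2PO4, 2-methylbut-2-ene (excess), t-BuOH–H2O, 0 °C → rt
Reagents that add atoms: sodium chlorite, [Na+].[O-]Cl=O
Why: Pinnick oxidation: chlorous acid adds to the aldehyde and fragments to the acid and hypochlorous acid, which the excess 2-methylbut-2-ene intercepts before it can reach C5=C6, and the benzoate and both alkene geometries are untouched at this pH.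

Step 13
Reactants: 24 dienoic acid
Product: 25 (5R,6R,9E,11R)-11-(benzoyloxy)-5,6-epoxy-1,1,5-trimethylcycloundec-9-ene-9-carboxylic acid (route numbering; target CNP0377917.1)
Conditions: 1,2:4,5-di-O-isopropylidene-β-D-erythro-2,3-hexodiulo-2,6-pyranose (0.5 equiv), Oxone, K2CO3, Na2B4O7/Na2EDTA buffer (pH about 10.5), Bu4NHSO4 (cat.), MeCN–dimethoxymethane, 0 °C; then NaH2PO4 to pH 4–5, EtOAc
Reagents that add atoms: potassium peroxymonosulfate (active part of Oxone), [K+].[O-]S(=O)(=O)OO
Why: Shi epoxidation: the D-fructose-derived ketone with Oxone delivers oxygen through a spiro transition state to the face of an E-trisubstituted alkene that gives the R,R-epoxide, the transfer is stereospecifically syn so that C4 and C7 stay trans, the electron-rich C5=C6 is chosen over C9=C10 (deactivated as the conjugated carboxylate), and because the E-alkene can swing through the 11-membered ring both faces are on offer and the catalyst should decide.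

Compound list
1 | isobutyraldehyde | CC(C)C=O | starting material
2 | 1,1-bis(phenylsulfonyl)ethylene | C=C(S(=O)(=O)c1ccccc1)S(=O)(=O)c1ccccc1 | starting material
3 | 1-(2-methylprop-1-en-1-yl)pyrrolidine (not isolated) | CC(C)=CN1CCCC1 | intermediate
4 | 2,2-dimethyl-4,4-bis(phenylsulfonyl)butanal | O=CC(C)(C)CC(S(=O)(=O)c1ccccc1)S(=O)(=O)c1ccccc1 | intermediate
5 | 5-bromo-2-methylpent-2-ene | CC(C)=CCCBr | starting material
6 | tert-butyldimethyl(prop-2-yn-1-yloxy)silane | C#CCO[Si](C)(C)C(C)(C)C | starting material
7 | (4-methylpent-3-en-1-yl)magnesium bromide (not isolated) | CC(C)=CCC[Mg]Br | intermediate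
8 | (4-methylpent-3-en-1-yl)copper (not isolated) | CC(C)=CCC[Cu] | intermediate
9 | (E)-alkenylcopper, Cu cis to the C8 chain (not isolated) | [Cu]/C=C(\CCC=C(C)C)CO[Si](C)(C)C(C)(C)C | intermediate
10 | (E)-tert-butyl{[2-(iodomethylidene)-6-methylhept-5-en-1-yl]oxy}dimethylsilane | I/C=C(\CCC=C(C)C)CO[Si](C)(C)C(C)(C)C | intermediate
11 | (E)-alkenylchromium(III) dichloride, chiral ligand omitted (not isolated) | Cl[Cr](Cl)/C=C(\CCC=C(C)C)CO[Si](C)(C)C(C)(C)C | intermediate
12 | (4R,5E)-6-(TBSO-methyl)-3,3,10-trimethyl-1,1-bis(phenylsulfonyl)undeca-5,9-dien-4-ol | CC(C)=CCC/C(CO[Si](C)(C)C(C)(C)C)=C\[C@@H](O)C(C)(C)CC(S(=O)(=O)c1ccccc1)S(=O)(=O)c1ccccc1 | intermediate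
13 | C11,C12-bis-TBS ether of 12 | CC(C)=CCC/C(CO[Si](C)(C)C(C)(C)C)=C\[C@@H](O[Si](C)(C)C(C)(C)C)C(C)(C)CC(S(=O)(=O)c1ccccc1)S(=O)(=O)c1ccccc1 | intermediate
14 | (2E,6E,8R)-C4 enal (not isolated) | O=C/C(C)=C/CC/C(CO[Si](C)(C)C(C)(C)C)=C\[C@@H](O[Si](C)(C)C(C)(C)C)C(C)(C)CC(S(=O)(=O)c1ccccc1)S(=O)(=O)c1ccccc1 | intermediate
15 | (2E,6E,8R)-C4 allylic alcohol | OC/C(C)=C/CC/C(CO[Si](C)(C)C(C)(C)C)=C\[C@@H](O[Si](C)(C)C(C)(C)C)C(C)(C)CC(S(=O)(=O)c1ccccc1)S(=O)(=O)c1ccccc1 | intermediate
16 | (2E,6E,8R)-C4 allylic methyl carbonate, cyclisation precursor | COC(=O)OC/C(C)=C/CC/C(CO[Si](C)(C)C(C)(C)C)=C\[C@@H](O[Si](C)(C)C(C)(C)C)C(C)(C)CC(S(=O)(=O)c1ccccc1)S(=O)(=O)c1ccccc1 | intermediate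
17 | π-allylpalladium / C3 carbanion zwitterion, written in its η1-C4 form, phosphines omitted (not isolated) | [Pd+]C/C(C)=C/CC/C(CO[Si](C)(C)C(C)(C)C)=C\[C@@H](O[Si](C)(C)C(C)(C)C)C(C)(C)C[C-](S(=O)(=O)c1ccccc1)S(=O)(=O)c1ccccc1 | intermediate
18 | (5E,9E,11R)-macrocyclic C3 bis-sulfone | CC1(C)CC(S(=O)(=O)c2ccccc2)(S(=O)(=O)c2ccccc2)C/C(C)=C/CC/C(CO[Si](C)(C)C(C)(C)C)=C\[C@H]1O[Si](C)(C)C(C)(C)C | intermediate
19 | macrocyclic C3 monosulfone, C3 epimers (not isolated) | CC1(C)CC(S(=O)(=O)c2ccccc2)C/C(C)=C/CC/C(CO[Si](C)(C)C(C)(C)C)=C\[C@H]1O[Si](C)(C)C(C)(C)C | intermediate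
20 | (5E,9E,11R)-bis-TBS cycloundecadiene | CC1(C)CCC/C(C)=C/CC/C(CO[Si](C)(C)C(C)(C)C)=C\[C@H]1O[Si](C)(C)C(C)(C)C | intermediate
21 | (5E,9E,11R)-C11,C12-diol | CC1(C)CCC/C(C)=C/CC/C(CO)=C\[C@H]1O | intermediate
22 | (5E,9E,11R)-C11-hydroxy C12-enal | CC1(C)CCC/C(C)=C/CC/C(C=O)=C\[C@H]1O | intermediate
23 | (5E,9E,11R)-C11-benzoate C12-enal | CC1(C)CCC/C(C)=C/CC/C(C=O)=C\[C@H]1OC(=O)c1ccccc1 | intermediate
24 | (5E,9E,11R)-C11-benzoate C12-acid | CC1(C)CCC/C(C)=C/CC/C(C(=O)O)=C\[C@H]1OC(=O)c1ccccc1 | intermediate
25 | (5R,6R,9E,11R)-epoxy acid, CNP0377917.1 | CC1(C)CCC[C@@]2(C)O[C@@H]2CC/C(C(=O)O)=C\[C@H]1OC(=O)c1ccccc1 | target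

Total step count: 13. Longest linear sequence: 12 (step 2, then steps 3–13, from 5 and 6; the branch from 1 and 2 through step 1 is equally long).

Steps most likely to fail

Step 7 (ring closure).
- What may go wrong: intermolecular alkylation may outrun the strained 11-membered closure. Syn–anti equilibration of the allyl unit may erode the E geometry, and the carbanion may attack the substituted terminus.
- Fallback: it sets out from 15. Appel bromination (CBr4, PPh3, CH2Cl2, 0 °C; neutral, so C3–H stays protonated) would give the allylic bromide F1.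
- Slow addition of the bromide to Cs2CO3 in DMF at about 1 mM would then close the same C3–C4 bond by direct SN2 displacement. No metal-bound allyl intermediate is involved, so the alkene geometry is locked.
- This comes back to the route at 18.

Step 3 (fragment union).
- What may go wrong: the alkenylchromium species may be protonated by C3–H. Addition to the neopentylic aldehyde may be sluggish, or facial control by the ligand may be insufficient.
- Fallback: it sets out from 4 and 10. LiHMDS (1.0 equiv, THF, −78 °C) would convert 4 into its C3 lithium salt F2; the aldehyde cannot enolise and the delocalised carbanion does not add to it.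
- t-BuLi (2 equiv, Et2O, −78 °C) would convert 10 with retention into the alkenyllithium F3. Their union gives the racemic alcohol F4.
- Dess–Martin oxidation gives the enone F5. Corey–Bakshi–Shibata reduction with the (S)-methyl-oxazaborolidine and catecholborane (toluene, −78 °C), the quaternary C1 flank acting as the large group, comes back to the route at 12.
- In either variant, residual 11S material should be shed after step 13 as a separable diastereomer.

Step 13 (epoxidation).
- What may go wrong: a conformational bias of the ring may override the catalyst and give poor or reversed facial selectivity.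
- Fallback: it turns such a bias to use and sets out from 23. NBS in THF–H2O (0 °C) would place bromine on the face that external electrophiles prefer and water on C5 from the other face, giving the bromohydrin F6.
- DBU (CH2Cl2, rt) closes the ring with inversion at C6 to the epoxy enal F7, so the oxygen sits on the face opposite to direct epoxidation.
- Pinnick oxidation as in step 12 comes back to the route at 25.

Further compounds
F1 | step 7 | (2E,6E,8R)-C4 allylic bromide | BrC/C(C)=C/CC/C(CO[Si](C)(C)C(C)(C)C)=C\[C@@H](O[Si](C)(C)C(C)(C)C)C(C)(C)CC(S(=O)(=O)c1ccccc1)S(=O)(=O)c1ccccc1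
F2 | step 3 | C3 lithium salt of aldehyde 4 | [Li+].O=CC(C)(C)C[C-](S(=O)(=O)c1ccccc1)S(=O)(=O)c1ccccc1
F3 | step 3 | (E)-alkenyllithium, Li cis to the C8 chain | [Li]/C=C(\CCC=C(C)C)CO[Si](C)(C)C(C)(C)C
F4 | step 3 | racemic C11 alcohol (5E) | CC(C)=CCC/C(CO[Si](C)(C)C(C)(C)C)=C\C(O)C(C)(C)CC(S(=O)(=O)c1ccccc1)S(=O)(=O)c1ccccc1
F5 | step 3 | C11 enone (C8 cis to C11) | CC(C)=CCC/C(CO[Si](C)(C)C(C)(C)C)=C\C(=O)C(C)(C)CC(S(=O)(=O)c1ccccc1)S(=O)(=O)c1ccccc1
F6 | step 13 | (5R,6S,9E,11R)-6-bromo-5-hydroxy benzoate enal | CC1(C)CCC[C@@](C)(O)[C@@H](Br)CC/C(C=O)=C\[C@H]1OC(=O)c1ccccc1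
F7 | step 13 | (5R,6R,9E,11R)-5,6-epoxy benzoate enal | CC1(C)CCC[C@@]2(C)O[C@@H]2CC/C(C=O)=C\[C@H]1OC(=O)c1ccccc1
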